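Everything rests on forming both C–Br bonds of ring A (the dibromo ring, C1 bearing CH2O) last, on the intact unsymmetrical dibenzyl ether. The feature exploited: C2 and C6 of ring A are ortho and para to the C3 oxygen, C5 is ortho only to the C4 oxygen, and the tribromo ring B has no C–H. A precursor with free C3–OH, an acetal on O4 and a bis-acetal ring B, namely 3-hydroxy-4-(methoxymethoxy)benzyl 2,3,6-tribromo-4,5-bis(methoxymethoxy)benzyl ether, should therefore take exactly two bromines, at C2 and C6, in one operation. Methoxymethyl groups let dilute aqueous acid, not a boron halide that would split the benzylic ether, finish the synthesis.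

Key step: step 9

Remark: the three oxygens masked through the key step are carried as methoxymethyl acetals, not methyl ethers, because BBr3 demethylation would be expected to turn the benzylic ether into benzyl bromides; O3 of ring A carries a triisopropylsilyl group during the coupling because that aryl silyl ether resists alkoxide better than a tert-butyldimethylsilyl ether.

Step 1
Reactants: 1 3,4-dihydroxybenzaldehyde
Product: 2 2,3,6-tribromo-4,5-dihydroxybenzaldehyde
Conditions: Br2 (3.3 equiv), AcOH, rt then 60 °C; aq. NaHSO3 work-up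
Reagents that add atoms: bromine (Br2), BrBr
Why: Exhaustive electrophilic aromatic bromination, in which each of the three ring C–H positions of 1 is ortho or para to a free catechol hydroxyl and should be substituted, while the un-ionised phenols in acidic AcOH keep ipso attack at the formyl-bearing carbon in check.

Step 2
Reactants: 2 2,3,6-tribromo-4,5-dihydroxybenzaldehyde
Product: 3 2,3,6-tribromo-4,5-bis(methoxymethoxy)benzaldehyde
Conditions: MOMCl (2.6 equiv), K2CO3 (3 equiv), acetone, 0 °C to rt
Reagents that add atoms: chloromethyl methyl ether (MOMCl), COCCl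
Why: Williamson-type O-alkylation of the two acidic bromophenol oxygens by the small, reactive chloromethyl ether should give the bis-acetal even though each oxygen is flanked by a substituent.

Step 3
Reactants: 3 2,3,6-tribromo-4,5-bis(methoxymethoxy)benzaldehyde
Product: 4 [2,3,6-tribromo-4,5-bis(methoxymethoxy)phenyl]methanol
Conditions: NaBH4, MeOH–THF, 0 °C
Reagents that add atoms: none
Why: Hydride reduction of the aldehyde by NaBH4 at 0 °C should leave the aryl bromides and the acetals untouched.

Step 4
Reactants: 4 [2,3,6-tribromo-4,5-bis(methoxymethoxy)phenyl]methanol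
Product: 5 2,3,6-tribromo-4,5-bis(methoxymethoxy)benzyl bromide
Conditions: CBr4, PPh3, CH2Cl2, 0 °C
Reagents that add atoms: carbon tetrabromide (CBr4), BrC(Br)(Br)Br
Why: Appel reaction, in which bromide displaces the alkoxyphosphonium group at the primary benzylic carbon under neutral conditions that the acetals tolerate.

Step 5
Reactants: 1 3,4-dihydroxybenzaldehyde
Product: 6 3-hydroxy-4-(methoxymethoxy)benzaldehyde
Conditions: MOMCl (1.0 equiv), K2CO3 (1.1 equiv), acetone, 0 °C to rt
Reagents that add atoms: chloromethyl methyl ether (MOMCl), COCCl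
Why: Regioselective Williamson-type O-alkylation, since the C4 hydroxyl para to the formyl group is much the more acidic and one equivalent of weak base should generate and alkylate that phenoxide only, leaving the C3 hydroxyl free.

Step 6
Reactants: 6 3-hydroxy-4-(methoxymethoxy)benzaldehyde
Product: 7 4-(methoxymethoxy)-3-[(triisopropylsilyl)oxy]benzaldehyde
Conditions: TIPSCl, imidazole, DMF, rt
Reagents that add atoms: triisopropylsilyl chloride (TIPSCl), CC(C)[Si](Cl)(C(C)C)C(C)C
Why: Imidazole-promoted silylation of the remaining phenol installs a bulky aryl silyl ether that should withstand NaBH4 and the alkoxide of step 8 yet fall to fluoride.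

Step 7
Reactants: 7 4-(methoxymethoxy)-3-[(triisopropylsilyl)oxy]benzaldehyde
Product: 8 {4-(methoxymethoxy)-3-[(triisopropylsilyl)oxy]phenyl}methanol
Conditions: NaBH4, MeOH–THF, 0 °C
Reagents that add atoms: none
Why: NaBH4 reduction of the aldehyde to the benzylic alcohol should proceed with the silyl ether and the acetal inert at 0 °C.

Step 8
Reactants: 8 {4-(methoxymethoxy)-3-[(triisopropylsilyl)oxy]phenyl}methanol; 5 2,3,6-tribromo-4,5-bis(methoxymethoxy)benzyl bromide
Product: 10 3-hydroxy-4-(methoxymethoxy)benzyl 2,3,6-tribromo-4,5-bis(methoxymethoxy)benzyl ether, via silyl ether 9 (not isolated)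
Conditions: 8 (1.1 equiv), NaH, THF, 0 °C; then 5 (1.0 equiv), n-Bu4NI (cat.), 0 °C to rt; then n-Bu4NF, rt; aq. NH4Cl
Reagents that add atoms: none
Why: Williamson ether synthesis by SN2 attack of the sodium alkoxide of 8 on the primary benzylic bromide 5 (2,6-dihalobenzyl bromides are competent electrophiles and cannot eliminate), followed in the same flask by fluoride cleavage of the aryl O–Si bond, with 5 as the limiting partner so that no electrophile is left when the phenoxide is released.

Step 9
Reactants: 10 3-hydroxy-4-(methoxymethoxy)benzyl 2,3,6-tribromo-4,5-bis(methoxymethoxy)benzyl ether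
Product: 11 2,6-dibromo-3-hydroxy-4-(methoxymethoxy)benzyl 2,3,6-tribromo-4,5-bis(methoxymethoxy)benzyl ether
Conditions: Br2 (2.05 equiv), NaOAc (3 equiv), AcOH–CH2Cl2, 0 °C to rt, dark; aq. Na2S2O3
Reagents that add atoms: bromine (Br2), BrBr
Why: Bromine attacks ring A para (C6) and ortho (C2) to the free C3 hydroxyl through arenium ions stabilised by the phenolic oxygen, and loss of a proton to acetate restores the arene each time (electrophilic aromatic substitution). The closest known reaction type is the hydroxyl-directed ortho/para bromination of isovanillin-type 3-hydroxy-4-alkoxyarenes with buffered bromine. No ring is closed and no stereocentre is created. The selectivity needed is C2 and C6 over C5 and over ipso attack at C1: C5 and C1 are ortho and para only to the C4 acetal oxygen, a weaker donor than the free phenol, and ring B has no C–H. Two equivalents of bromine should hold the reaction at the dibromide, and NaOAc removes HBr so that neither the acetals nor the electron-rich benzylic ether is cleaved.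

Step 10
Reactants: 11 2,6-dibromo-3-hydroxy-4-(methoxymethoxy)benzyl 2,3,6-tribromo-4,5-bis(methoxymethoxy)benzyl ether
Product: 12 2,6-dibromo-3,4-dihydroxybenzyl 2,3,6-tribromo-4,5-dihydroxybenzyl ether
Conditions: 3 M aq. HCl, THF, 45 °C, argon
Reagents that add atoms: none
Why: Acid-catalysed hydrolysis of the three aryl methoxymethyl acetals (acetal cleavage through an oxocarbenium ion with the bromophenol as leaving group) should be complete in dilute acid well before the benzylic ether ionises, since four ortho bromines slow that ionisation, and no bromide is delivered to benzylic carbon as a boron halide would do.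

Compound list
1 | 3,4-dihydroxybenzaldehyde | O=Cc1ccc(O)c(O)c1 | starting material
2 | 2,3,6-tribromo-4,5-dihydroxybenzaldehyde | O=Cc1c(Br)c(O)c(O)c(Br)c1Br | intermediate
3 | 2,3,6-tribromo-4,5-bis(methoxymethoxy)benzaldehyde | O=Cc1c(Br)c(OCOC)c(OCOC)c(Br)c1Br | intermediate
4 | [2,3,6-tribromo-4,5-bis(methoxymethoxy)phenyl]methanol | OCc1c(Br)c(OCOC)c(OCOC)c(Br)c1Br | intermediate
5 | 2,3,6-tribromo-4,5-bis(methoxymethoxy)benzyl bromide | BrCc1c(Br)c(OCOC)c(OCOC)c(Br)c1Br | intermediate
6 | 3-hydroxy-4-(methoxymethoxy)benzaldehyde | COCOc1ccc(C=O)cc1O | intermediate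
7 | 4-(methoxymethoxy)-3-[(triisopropylsilyl)oxy]benzaldehyde | COCOc1ccc(C=O)cc1O[Si](C(C)C)(C(C)C)C(C)C | intermediate
8 | {4-(methoxymethoxy)-3-[(triisopropylsilyl)oxy]phenyl}methanol | COCOc1ccc(CO)cc1O[Si](C(C)C)(C(C)C)C(C)C | intermediate
9 | 4-(methoxymethoxy)-3-[(triisopropylsilyl)oxy]benzyl 2,3,6-tribromo-4,5-bis(methoxymethoxy)benzyl ether | COCOc1ccc(COCc2c(Br)c(OCOC)c(OCOC)c(Br)c2Br)cc1O[Si](C(C)C)(C(C)C)C(C)C | intermediate
10 | 3-hydroxy-4-(methoxymethoxy)benzyl 2,3,6-tribromo-4,5-bis(methoxymethoxy)benzyl ether | COCOc1ccc(COCc2c(Br)c(OCOC)c(OCOC)c(Br)c2Br)cc1O | intermediate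
11 | 2,6-dibromo-3-hydroxy-4-(methoxymethoxy)benzyl 2,3,6-tribromo-4,5-bis(methoxymethoxy)benzyl ether | COCOc1cc(Br)c(COCc2c(Br)c(OCOC)c(OCOC)c(Br)c2Br)c(Br)c1O | intermediate
12 | 2,6-dibromo-3,4-dihydroxybenzyl 2,3,6-tribromo-4,5-dihydroxybenzyl ether | Oc1cc(Br)c(COCc2c(Br)c(O)c(O)c(Br)c2Br)c(Br)c1O | target

Total step count: 10. Longest linear sequence: 7 (steps 1, 2, 3, 4, 8, 9, 10).

Steps most likely to fail

Step 9. Bromination may overrun to C5, attack C1 ipso with loss of the benzylic carbon, or stall after the first bromine because C2 is hindered. The fallback installs both ring A bromines before the ether bond is made. It sets out from 6: buffered bromine (2 equiv, NaOAc, AcOH) should give 2,6-dibromo-3-hydroxy-4-(methoxymethoxy)benzaldehyde F1. MOMCl and K2CO3 should then give 2,6-dibromo-3,4-bis(methoxymethoxy)benzaldehyde F2, and NaBH4 the alcohol [2,6-dibromo-3,4-bis(methoxymethoxy)phenyl]methanol F3. Williamson coupling of the sodium alkoxide of that alcohol with bromide 5 (NaH, THF, n-Bu4NI) should give 2,6-dibromo-3,4-bis(methoxymethoxy)benzyl 2,3,6-tribromo-4,5-bis(methoxymethoxy)benzyl ether F4. The acid hydrolysis of step 10 then returns to the route at 12.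

Step 10. Aqueous acid may ionise the benzylic ether, giving solvolysis to the two benzyl alcohols, before all three acetals are hydrolysed. The fallback exchanges the acetals for silyl groups under buffered, non-protic conditions. It sets out from 11: TMSOTf and 2,2'-bipyridyl in CH2Cl2 at 0 °C should convert the aryl methoxymethyl ethers and the free phenol into 2,6-dibromo-3,4-bis(trimethylsilyloxy)benzyl 2,3,6-tribromo-4,5-bis(trimethylsilyloxy)benzyl ether F5. Neutral water should cleave this on work-up, returning to the route at 12.

Step 8. The alkoxide of 8 may strip the silyl group from the aryl oxygen, leading to aryl O-alkylation, or substitution at the doubly ortho-brominated benzylic carbon may be too slow. The fallback reverses the roles of the partners. It sets out from 8 and 4: MsCl and Et3N followed by LiCl should give 4-(methoxymethoxy)-3-[(triisopropylsilyl)oxy]benzyl chloride F6, a reactive electrophile of the 4-alkoxybenzyl chloride type. The sodium alkoxide of alcohol 4 (NaH, THF, 0 °C) should alkylate it quickly, returning to the route at 9, which fluoride converts into 10 as before.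

Further compounds
F1 | step 9 | 2,6-dibromo-3-hydroxy-4-(methoxymethoxy)benzaldehyde | COCOc1cc(Br)c(C=O)c(Br)c1O
F2 | step 9 | 2,6-dibromo-3,4-bis(methoxymethoxy)benzaldehyde | COCOc1cc(Br)c(C=O)c(Br)c1OCOC
F3 | step 9 | [2,6-dibromo-3,4-bis(methoxymethoxy)phenyl]methanol | COCOc1cc(Br)c(CO)c(Br)c1OCOC
F4 | step 9 | 2,6-dibromo-3,4-bis(methoxymethoxy)benzyl 2,3,6-tribromo-4,5-bis(methoxymethoxy)benzyl ether | COCOc1cc(Br)c(COCc2c(Br)c(OCOC)c(OCOC)c(Br)c2Br)c(Br)c1OCOC
F5 | step 10 | 2,6-dibromo-3,4-bis(trimethylsilyloxy)benzyl 2,3,6-tribromo-4,5-bis(trimethylsilyloxy)benzyl ether | C[Si](C)(C)Oc1cc(Br)c(COCc2c(Br)c(O[Si](C)(C)C)c(O[Si](C)(C)C)c(Br)c2Br)c(Br)c1O[Si](C)(C)C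
F6 | step 8 | 4-(methoxymethoxy)-3-[(triisopropylsilyl)oxy]benzyl chloride | COCOc1ccc(CCl)cc1O[Si](C(C)C)(C(C)C)C(C)C
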